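**Plan**

- Feature: ring A with C7–C8–C9 and ring B with C7'–C8'–C9' are the same 3,5-dimethoxy-4-oxyphenyl-C3 unit, joined only by the C8–O–C4' ether. The skeleton is therefore a dimer of one phenol, 2,6-dimethoxy-4-propenylphenol.
- Retrosynthesis: the antipode is added back (resolution), the C9' hydroxyl is returned to a methyl and the ring A 4-O-methyl to a phenol. The key cut then removes C8–O4' and C7–OAc together, leaving two molecules of the propenylphenol and acetic acid; the propenylphenol comes from commercial 4-allyl-2,6-dimethoxyphenol.
- Forward: no ring is formed. The two C6–C3 halves are joined once, in step 2 (oxidative coupling and acetate capture in one flask); afterwards only the periphery changes (O-methylation, allylic oxidation at C9', 1,2-reduction).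
- Stereochemistry: C8 arises in the radical coupling and C7 in the acetate addition, neither under absolute control. The threo racemate is taken by chromatography after step 2 and the (7R,8R) enantiomer by preparative chiral HPLC in the last step; the E alkene is the thermodynamic one and is kept.

Key step: step 2

Remark: compounds 6 to 9 are racemic; they are named rac-(1R,2R) and drawn as the enantiomer that leads to the target, and the racemic quinone methide 5, with one stereocentre, is drawn without a descriptor.

**Route**

Step 1
Reactants: 1 4-allyl-2,6-dimethoxyphenol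
Product: 2 (E)-2,6-dimethoxy-4-(prop-1-enyl)phenol
Conditions: RuCl2(PPh3)3 (cat.), toluene, 110 °C, argon
Reagents that add atoms: none
Why: Ruthenium-hydride catalysed alkene isomerisation (insertion then β-hydride elimination) moves the terminal double bond into conjugation with the arene, where the (E)-alkene is the thermodynamic product; no stereocentre is formed and any minor Z isomer is removed by chromatography.

Step 2
Reactants: 2 (E)-2,6-dimethoxy-4-(prop-1-enyl)phenol (two molecules); 3 acetic acid
Product: 6 rac-(1R,2R)-2-[2,6-dimethoxy-4-[(E)-prop-1-enyl]phenoxy]-1-(4-hydroxy-3,5-dimethoxyphenyl)propyl acetate (threo), via phenoxyl radical 4 (not isolated), via quinone methide 5 (not isolated)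
Conditions: Ag2O (0.6 equiv per phenol), 4 Å MS, dry CH2Cl2, rt, dark, argon; filter through Celite; then glacial AcOH (excess), rt; flash chromatography (threo isomer)
Reagents that add atoms: acetic acid (compound 3), CC(=O)O
Why: Ag2O takes one electron and one proton from each molecule of 2 to give the phenoxyl radical 4, whose spin sits on the phenolic oxygen, on C1 and on C8, and combination of C8 of one radical with the oxygen of the other forms the C8–O4' bond and leaves the first unit as the para-quinone methide 5. Acetic acid, added once the silver has been filtered off, activates the quinone methide carbonyl by hydrogen bonding and adds through oxygen to C7 in a 1,6 sense, so that ring A rearomatises and the C7–OAc bond is made. The closest known reaction types are the oxidative dehydrodimerisation of 4-propenylphenols to 8-O-4' quinone methides and the conjugate addition of oxygen nucleophiles, carboxylic acids among them, to para-quinone methides; no ring is closed. C8 is created in the radical combination without any chiral influence and is racemic, and C7 is created under no more than 1,2-induction from C8, so threo and erythro acetates are both expected and the threo racemate 6 is taken by chromatography. The selectivity needed is C8–O over C8–C8 and over coupling at ring carbons: the two methoxy groups flanking the phenol close the ortho positions and both partners are the same molecule, so no cross-coupling question arises and the C8–C8 dimer is the by-product to be removed. Filtering before the acid is added keeps the liberated phenol of 6 away from the oxidant and leaves the water formed in the oxidation on the molecular sieves, away from 5.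

Step 3
Reactants: 6 rac-(1R,2R)-2-[2,6-dimethoxy-4-[(E)-prop-1-enyl]phenoxy]-1-(4-hydroxy-3,5-dimethoxyphenyl)propyl acetate
Product: 7 rac-(1R,2R)-2-[2,6-dimethoxy-4-[(E)-prop-1-enyl]phenoxy]-1-(3,4,5-trimethoxyphenyl)propyl acetate
Conditions: CH2N2 (excess, ethereal), Et2O/CH2Cl2, 0 °C to rt; excess reagent purged with argon
Reagents that add atoms: diazomethane, C=[N+]=[N-]
Why: O-methylation of a phenol by a diazoalkane proceeds by proton transfer and immediate collapse of the methyldiazonium phenoxide ion pair, so no base is present and the phenoxide should not live long enough to expel the para-benzylic acetate as a quinone methide; both stereocentres are untouched.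

Step 4
Reactants: 7 rac-(1R,2R)-2-[2,6-dimethoxy-4-[(E)-prop-1-enyl]phenoxy]-1-(3,4,5-trimethoxyphenyl)propyl acetate
Product: 8 rac-(1R,2R)-2-[2,6-dimethoxy-4-[(E)-3-oxoprop-1-enyl]phenoxy]-1-(3,4,5-trimethoxyphenyl)propyl acetate
Conditions: SeO2 (1.5 equiv), 1,4-dioxane, 100 °C
Reagents that add atoms: selenium dioxide, O=[Se]=O
Why: Riley allylic oxidation (ene reaction at the alkene, [2,3]-sigmatropic shift of the allylseleninic acid, then oxidation of the allylic alcohol level to the aldehyde) converts the C9' methyl of the (E)-propenylarene into the conjugated (E)-enal, as is usual for propenyl side chains of neolignans; the C7–H is deactivated by its acetoxy group and the stereocentres are not involved, and any allylic alcohol left at the intermediate oxidation level is compound 9 and is carried along.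

Step 5
Reactants: 8 rac-(1R,2R)-2-[2,6-dimethoxy-4-[(E)-3-oxoprop-1-enyl]phenoxy]-1-(3,4,5-trimethoxyphenyl)propyl acetate
Product: 9 rac-(1R,2R)-2-[4-[(E)-3-hydroxyprop-1-enyl]-2,6-dimethoxyphenoxy]-1-(3,4,5-trimethoxyphenyl)propyl acetate
Conditions: NaBH4, CeCl3·7H2O, MeOH, 0 °C, short reaction time
Reagents that add atoms: none
Why: Luche reduction delivers hydride to the carbonyl carbon only (1,2-reduction), giving the (E)-allylic alcohol without touching the alkene, and the secondary acetate should survive the brief exposure at 0 °C.

Step 6
Reactants: 9 rac-(1R,2R)-2-[4-[(E)-3-hydroxyprop-1-enyl]-2,6-dimethoxyphenoxy]-1-(3,4,5-trimethoxyphenyl)propyl acetate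
Product: 10 (1R,2R)-2-[4-[(E)-3-hydroxyprop-1-enyl]-2,6-dimethoxyphenoxy]-1-(3,4,5-trimethoxyphenyl)propyl acetate (the target, 7R,8R)
Conditions: preparative HPLC, amylose tris(3,5-dimethylphenylcarbamate) on silica, n-hexane/i-PrOH, rt
Reagents that add atoms: none
Why: Resolution of a racemate by chromatography on a chiral stationary phase, where the two antipodes form diastereomeric adsorbates with the carbamate selector and elute apart; no bond is made or broken, and the (1R,2R) antipode is to be identified by electronic circular dichroism against a computed spectrum and by the sign of its optical rotation.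

**Compound list**

1 | 4-allyl-2,6-dimethoxyphenol | C=CCc1cc(OC)c(O)c(OC)c1 | starting material
2 | (E)-2,6-dimethoxy-4-(prop-1-enyl)phenol | COc1cc(/C=C/C)cc(OC)c1O | intermediate
3 | acetic acid | CC(=O)O | starting material
4 | 2,6-dimethoxy-4-[(E)-prop-1-enyl]phenoxyl radical | COc1cc(/C=C/C)cc(OC)c1[O] | intermediate (not isolated)
5 | racemic 4-[2-[2,6-dimethoxy-4-[(E)-prop-1-enyl]phenoxy]propylidene]-2,6-dimethoxycyclohexa-2,5-dien-1-one (8-O-4' quinone methide) | COC1=CC(=CC(C)Oc2c(OC)cc(/C=C/C)cc2OC)C=C(OC)C1=O | intermediate (not isolated)
6 | rac-(1R,2R)-2-[2,6-dimethoxy-4-[(E)-prop-1-enyl]phenoxy]-1-(4-hydroxy-3,5-dimethoxyphenyl)propyl acetate (threo) | COc1cc([C@@H](OC(C)=O)[C@@H](C)Oc2c(OC)cc(/C=C/C)cc2OC)cc(OC)c1O | intermediate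
7 | rac-(1R,2R)-2-[2,6-dimethoxy-4-[(E)-prop-1-enyl]phenoxy]-1-(3,4,5-trimethoxyphenyl)propyl acetate | COc1cc([C@@H](OC(C)=O)[C@@H](C)Oc2c(OC)cc(/C=C/C)cc2OC)cc(OC)c1OC | intermediate
8 | rac-(1R,2R)-2-[2,6-dimethoxy-4-[(E)-3-oxoprop-1-enyl]phenoxy]-1-(3,4,5-trimethoxyphenyl)propyl acetate | COc1cc([C@@H](OC(C)=O)[C@@H](C)Oc2c(OC)cc(/C=C/C=O)cc2OC)cc(OC)c1OC | intermediate
9 | rac-(1R,2R)-2-[4-[(E)-3-hydroxyprop-1-enyl]-2,6-dimethoxyphenoxy]-1-(3,4,5-trimethoxyphenyl)propyl acetate | COc1cc([C@@H](OC(C)=O)[C@@H](C)Oc2c(OC)cc(/C=C/CO)cc2OC)cc(OC)c1OC | intermediate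
10 | (1R,2R)-2-[4-[(E)-3-hydroxyprop-1-enyl]-2,6-dimethoxyphenoxy]-1-(3,4,5-trimethoxyphenyl)propyl acetate | COc1cc([C@@H](OC(C)=O)[C@@H](C)Oc2c(OC)cc(/C=C/CO)cc2OC)cc(OC)c1OC | target

**Totals and risks**

Total step count: 6. Longest linear sequence: 6 steps (1 to 10).

Steps most likely to fail:

Step 2. What may go wrong: radical combination at C8–C8 outrunning C8–O combination, further oxidation of the dimer, and acetate addition at C7 with too little threo preference. The fallback makes the C8–O bond by ionic etherification and sets C7 by hydride reduction; it sets out from 2 and comes back at 7, bypassing steps 2 and 3. 1-(3,4,5-Trimethoxyphenyl)propan-1-one F1 is brominated at the α-carbon with CuBr2 (EtOAc/CHCl3, reflux) to racemic 2-bromo-1-(3,4,5-trimethoxyphenyl)propan-1-one F2. The potassium phenoxide of 2 (K2CO3, butanone, reflux) displaces the bromide in a Williamson etherification to give racemic 2-[2,6-dimethoxy-4-[(E)-prop-1-enyl]phenoxy]-1-(3,4,5-trimethoxyphenyl)propan-1-one F3. Reduction with LiBH(s-Bu)3 in THF at −78 °C, under Felkin–Anh control with the aryloxy group anti to the incoming hydride, should favour rac-(1R,2R)-2-[2,6-dimethoxy-4-[(E)-prop-1-enyl]phenoxy]-1-(3,4,5-trimethoxyphenyl)propan-1-ol F4 (threo), which is freed from erythro material by chromatography. Acetylation (Ac2O, pyridine, DMAP) then gives 7.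

Step 3. What may go wrong: ionisation of the phenol followed by expulsion of the para-benzylic acetate (return to the quinone methide), which would scramble C7 or lose the ester, or incomplete methylation of the doubly ortho-substituted phenol. The fallback brings in the acetate only after the phenol has been methylated; it sets out from quinone methide 5 (made from 2 as in step 2) and comes back at 7. Water (THF/H2O, rt) is added to 5 in place of acetic acid, and separation from the erythro isomer gives rac-(1R,2R)-4-[2-[2,6-dimethoxy-4-[(E)-prop-1-enyl]phenoxy]-1-hydroxypropyl]-2,6-dimethoxyphenol F5 (threo), whose benzylic hydroxyl cannot leave under basic conditions. MeI/K2CO3 in acetone methylates the phenol to the threo alcohol rac-(1R,2R)-2-[2,6-dimethoxy-4-[(E)-prop-1-enyl]phenoxy]-1-(3,4,5-trimethoxyphenyl)propan-1-ol F4, and acetylation (Ac2O, pyridine, DMAP) returns to 7.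

Step 4. What may go wrong: over-oxidation of the enal, stalling at mixed oxidation levels, or acidolysis of the benzylic acetate by selenous acid at 100 °C. The fallback brings in C9' at the aldehyde level as a whole fragment by olefin cross-metathesis; it sets out from 7 and comes back at 8. Crotonaldehyde with the second-generation Hoveyda–Grubbs catalyst (CH2Cl2, 40 °C) exchanges the ethylidene end of the propenyl group for a formylmethylidene unit, releases but-2-ene and should give the (E)-enal 8 directly; no new compound is made on the way.

**Further compounds**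

F1 | step 2 | 1-(3,4,5-trimethoxyphenyl)propan-1-one | CCC(=O)c1cc(OC)c(OC)c(OC)c1
F2 | step 2 | racemic 2-bromo-1-(3,4,5-trimethoxyphenyl)propan-1-one | CC(Br)C(=O)c1cc(OC)c(OC)c(OC)c1
F3 | step 2 | racemic 2-[2,6-dimethoxy-4-[(E)-prop-1-enyl]phenoxy]-1-(3,4,5-trimethoxyphenyl)propan-1-one | COc1cc(C(=O)C(C)Oc2c(OC)cc(/C=C/C)cc2OC)cc(OC)c1OC
F4 | step 2 | rac-(1R,2R)-2-[2,6-dimethoxy-4-[(E)-prop-1-enyl]phenoxy]-1-(3,4,5-trimethoxyphenyl)propan-1-ol (threo) | COc1cc([C@@H](O)[C@@H](C)Oc2c(OC)cc(/C=C/C)cc2OC)cc(OC)c1OC
F5 | step 3 | rac-(1R,2R)-4-[2-[2,6-dimethoxy-4-[(E)-prop-1-enyl]phenoxy]-1-hydroxypropyl]-2,6-dimethoxyphenol (threo) | COc1cc([C@@H](O)[C@@H](C)Oc2c(OC)cc(/C=C/C)cc2OC)cc(OC)c1O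
F0 | step 4 | none | none
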